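The readings were computed from invented constants, noise included.

Reckon the leftover reagent first. The listed steps spend one reagent per starting material, so the fraction of the reagent charge you lose is the fraction of starting material converted times the draw, the charge of starting material over the charge of reagent, here 0.909 for cedar. In cedar that value makes starting material the limiting reagent.

the same everywhere: starting material 0.050 M; free catalyst 0.14 mM

| run | reagent | remark | time |
|---|---|---|---|
| Sunday's | 0.065 M | run made earlier |  |
| Thursday's | 0.085 M | run made earlier |  |
| Wednesday's | 0.14 M | run made earlier |  |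
| ash | 0.150 M |  | 5.0 min |
| cedar | 0.0550 M |  | 20 min |

| run | time / min | product / % |
|---|---|---|
| Sunday's | 2.00 | 3.4 |
| Sunday's | 5.00 | 9.4 |
| Sunday's | 10.0 | 18.7 |
| Sunday's | 15.0 | 23.9 |
| Sunday's | 20.0 | 33.4 |
| Thursday's | 4.00 | 8.8 |
| Thursday's | 8.00 | 16.6 |
| Thursday's | 12.0 | 24.8 |
| Thursday's | 15.0 | 30.0 |
| Thursday's | 20.0 | 37.8 |
| Wednesday's | 2.00 | 5.4 |
| Wednesday's | 5.00 | 12.3 |
| Wednesday's | 10.0 | 24.9 |
| Wednesday's | 15.0 | 34.7 |
| Wednesday's | 20.0 | 44.8 |

(standard deviation of a reading: 1 percentage point)

- the analysis behind the earlier runs scatters by 1 percentage point, standard deviation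
- on the list of suspects stand: starting material + free catalyst <-> catalyst intermediate A; reagent + catalyst intermediate A -> catalyst intermediate B; catalyst intermediate B -> by-product + catalyst intermediate C; catalyst intermediate C -> free catalyst + product

* the winner by amount of product, in percent of the starting material charged; "neither" if no more than 2 percentage points parts them (ash / cedar / neither)
* how much product is there at the end, in percent of the starting material charged: ash
* how much product is there at the end, in percent of the starting material charged: cedar

Who wins? Sunday's and Wednesday's readings at 20.0 min give product going as reagent to the power 0.383, a reading with its scatter. So ash's larger charge buys a factor of 1.47, but cedar has a time factor of 4.00. My pick is cedar.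

How much does ash make? Scaling Wednesday's reading at 5.00 min gives 12.6 %. Its draw of 0.333 then leaves 95.8 % of its reagent, so I leave the correction out of this estimate.

Does spent reagent spoil cedar? Scaling Sunday's last reading gives 31.3 %. That leaves cedar 71.5 % of its reagent, and Sunday's, with a draw of 0.769, kept 74.3 %. The two run down alike, so the correction nearly cancels in the scaling.

The forecast also names cedar, with ash at 13 % (11.8 % to 14.2 %) and cedar at 29.5 % (27.5 % to 32 %), “just below Sunday's run”. Its cedar figure is lower than mine.

The flask gives cedar: cedar 29.5 %, ash 13.3 %, both inside the forecast's ranges.

    starting material + free catalyst ⇌ catalyst intermediate A (K = 4.80 L mol⁻¹, k = 31.3 L mol⁻¹ s⁻¹)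
    reagent + catalyst intermediate A → catalyst intermediate B (k = 17.7 L mol⁻¹ s⁻¹)
    catalyst intermediate B → by-product + catalyst intermediate C (k = 0.753 s⁻¹)
    catalyst intermediate C → free catalyst + product (k = 0.467 s⁻¹)

Ash reads 13.3 % chiefly because of the short time given: at 50.0 min the same flask stands at 85.7 %. Cedar's shrinking reagent supply is a part of its shortfall: with that shrinking taken away, the reagent held at its charge, cedar goes from 29.5 % to 32.1 %, a gain of 2.7 percentage points. The draw tells how far the supply shrinks: applied to cedar's conversion of 29.6 %, it gives 73.1 % of the reagent left, and cedar holds 73 %. The neighbour of cedar charged with 0.013 M of starting material has a draw of 0.236, which at its conversion gives 90.0 %, and that flask holds 90 %.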